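In a one-step world the reagent meets starting material and nothing else, so one equivalent is enough for a full yield of target, but this flask has a fork.

    starting material + reagent + free catalyst → free catalyst + target (k1 = 1.6 /M²/min)
    second substrate + reagent + free catalyst → free catalyst + second product (k2 = 2.7 /M²/min)
    reagent ⇌ dormant form (K3 = 0.66, k3 = 0.018 /min)
    free catalyst → spent catalyst (k4 = 0.0072 /min)

all flasks: second substrate 1.00 equiv; free catalyst 10 mol%

| flask | starting material | reagent | time | remark |
|---|---|---|---|---|
| violet | 0.50 M (fed, over 1.00 h) | 1.00 equiv | 1.0 h | a stirred flask in which starting material is dosed at a steady rate over 1.00 h without added volume, worked up at 1.0 h |
| green | 0.50 M | 1.00 equiv |  | a single well-mixed tank run continuously and read at steady state, 1.0 h in it on average |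
| red | 0.50 M | 1.00 equiv (fed, over 1.00 h) | 1.0 h | all but reagent at the start; reagent goes in evenly over 1.00 h, the run ends at 1.0 h |
| teal | 0.50 M | 1.00 equiv | 1.0 h | a closed flask charged with all of it at once and left for 1.0 h |

- the set-up with the highest amount of target at the outlet or at the end, in percent of the starting material put in ("none" if the first two lie within 2 percentage points) (violet / green / red / teal / none)
- amount of target at the outlet or at the end, in percent of the starting material put in, violet
- amount of target at the outlet or at the end, in percent of the starting material put in, green
- amount of target at the outlet or at the end, in percent of the starting material put in, red
- amount of target at the outlet or at the end, in percent of the starting material put in, teal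

- the stated concentrations are those of everything mixed, before any reaction; amounts are the same in each set-up
- the feed brings no volume worth counting
- run time (violet): 1.0 h

Follow one reagent molecule in the teal flask. Let a and b be the fractions of starting material and second substrate still left. Both paths use the same reagent and free catalyst, so the molecule's chance of making target is k1·a/(k1·a + k2·b). At the start a equals b, the chance is 37.2%, and with one equivalent of reagent that is my first estimate of the yield.

But the chance moves. Second substrate is used faster than starting material, so b falls below a. Dividing the two rates cancels reagent and catalyst, and what remains is the exponent n, how many times faster second substrate goes, the selectivity factor 1.69: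

b = a^n

(1 − a) + (1 − b) = one charge of reagent

Try a = 0.628. Then b = 0.456, and the balance asks for a = 0.544. Midway, a = 0.586 and b = 0.406, which sum to 0.992, close enough. So with its reagent all used, I reckon teal at about 41.4% target.

That spends the whole reagent charge within the hour, which is doubtful. Catalyst decay does not bend the curve, since catalyst cancels from n, and its half-life of 96.3 min is longer than the run. The dormant form holds reagent back, taking 14.3% of the reagent's first moves. This is a start value, and I use it as a guess for the reagent idle at the end. Each idle molecule costs target at the late chance a/(a + n·b) = 46.1%, so I commit to 34.8% for teal.

The red flask has both substrates from the start, so the same curve holds there, but I reckon no point on it. The violet flask starts with no starting material, so the curve fails there, and the green tank needs its own balance, which I leave open.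

The forecast gives 14% for violet, 28% for green, 26% for red and 34% for teal, against my 34.8%, and picks teal. Its ground: “The second substrate takes reagent faster than the starting material and reagent is limiting”.

The simulation gives 14.9% for violet, 27.9% for green, 25.6% for red and 35.5% for teal, so teal leads. At 1.00 h, teal holds 64% of its starting material; raised to 1.69, that gives 47.7%, and the flask reads 48% of second substrate. Now take teal with 4.00 equiv of second substrate. With a close to one, b is about one minus n(one minus a), so spending the whole reagent charge gives a target fraction of 12.9%. That flask ends at 13.2% target, with 0.26% of its reagent left.

All constants are made up; the flask was simulated.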